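**Plan**

1. Retrosynthesis: the three phenols are unmasked last (MOM ethers). The C3–H stereocentre is traced back to the achiral isoflavone (C2=C3). The isoflavone is then cut at C3 twice at once, at the C3–aryl bond and by excising C3 from the pyranone ring, leaving a 3-silyloxybenzofuran (ring A plus furan ring) and a ring-B aryl(chloro)carbene.
2. Enabling feature: in ring C, C3 lies between the enol-ether carbon C2 (on O1) and the carbonyl carbon C4. The unit O1–C2=C3–C4=O is the ring-opened (oxyallyl cation) form of a chlorocyclopropane fused to the 2,3-bond of a 3-oxybenzofuran, so ring C can be grown from the five-membered furanone ring by inserting the aryl-bearing carbon.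
3. Forward, ring A: 4,6-dihydroxybenzofuran-3(2H)-one → bis-MOM ether → silyl enol ether. Ring B: 2,4-dihydroxybenzaldehyde → 4-O-MOM → propargyl ether → Claisen/ortho-quinone methide oxa-6π closure to the 2,2-dimethylchromene → nitrile → amidine → chlorodiazirine.
4. The key step joins the two halves and expands the furan ring to the pyranone ring in one operation. Ring order: chromene ring first, ring C last.
5. Stereochemistry: C3 is set by catalyst control in a Ru-catalysed asymmetric transfer hydrogenation with dynamic kinetic resolution, giving the cis-(3S,4S) alcohol. C4 is then re-oxidised and the MOM groups are removed under mild acid.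

Key step: step 9

Remark: the target is the (3S)-isoflavanone; the sense of the transfer hydrogenation is assigned by analogy with the reduction of 4-chromanone by the same catalyst.

**Route**

Step 1
Reactants: 1 4,6-dihydroxybenzofuran-3(2H)-one
Product: 2 4,6-bis(methoxymethoxy)benzofuran-3(2H)-one
Conditions: MOMCl (3 equiv), i-Pr2NEt, CH2Cl2, 0 °C → 40 °C
Reagents that add atoms: chloromethyl methyl ether, COCCl
Why: Williamson-type O-alkylation of both phenols should mask them as acetals that tolerate amide bases, carbene chemistry and transfer hydrogenation, the phenoxides being far more nucleophilic than the C2 methylene of the neutral ketone.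

Step 2
Reactants: 2 4,6-bis(methoxymethoxy)benzofuran-3(2H)-one
Product: 3 tert-butyl{[4,6-bis(methoxymethoxy)benzofuran-3-yl]oxy}dimethylsilane
Conditions: KN(SiMe3)2, THF, −78 °C; TBSCl, −78 → 0 °C
Reagents that add atoms: tert-butyldimethylsilyl chloride, CC(C)(C)[Si](C)(C)Cl
Why: deprotonation at C2 gives an aromatic 3-benzofuranolate that should be silylated on oxygen (silyl enol ether formation), turning the ketone into the electron-rich C2=C3 bond the carbene needs.

Step 3
Reactants: 4 2,4-dihydroxybenzaldehyde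
Product: 5 2-hydroxy-4-(methoxymethoxy)benzaldehyde
Conditions: MOMCl (1.05 equiv), i-Pr2NEt, CH2Cl2, 0 °C
Reagents that add atoms: chloromethyl methyl ether, COCCl
Why: the 2-OH is held in a hydrogen bond to the aldehyde, so Williamson mono-alkylation should occur selectively at the free 4-OH.

Step 4
Reactants: 5 2-hydroxy-4-(methoxymethoxy)benzaldehyde
Product: 6 4-(methoxymethoxy)-2-[(2-methylbut-3-yn-2-yl)oxy]benzaldehyde
Conditions: 3-chloro-3-methylbut-1-yne, DBU, CuCl2 (cat.), MeCN, 0 °C → rt
Reagents that add atoms: 3-chloro-3-methylbut-1-yne, CC(C)(Cl)C#C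
Why: copper-catalysed propargylic etherification (ionisation of the tertiary chloride through a copper acetylide) should O-alkylate even the hydrogen-bonded phenol and avoids an SN2 reaction at a tertiary carbon.

Step 5
Reactants: 6 4-(methoxymethoxy)-2-[(2-methylbut-3-yn-2-yl)oxy]benzaldehyde
Product: 9 5-(methoxymethoxy)-2,2-dimethyl-2H-chromene-8-carbaldehyde, via allenylphenol 7 (not isolated), via ortho-quinone methide 8 (not isolated)
Conditions: o-xylene, 140 °C
Reagents that add atoms: none
Why: aromatic propargyl Claisen rearrangement to C3 (the only free ortho position), enolisation, 1,5-hydrogen shift and oxa-6π electrocyclisation should give the chromene with its pyran oxygen next to the formyl-bearing carbon, which is the 2',3'-fusion of ring B.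

Step 6
Reactants: 9 5-(methoxymethoxy)-2,2-dimethyl-2H-chromene-8-carbaldehyde
Product: 12 5-(methoxymethoxy)-2,2-dimethyl-2H-chromene-8-carbonitrile, via oxime 10 (not isolated), via oxime acetate 11 (not isolated)
Conditions: NH2OH·HCl, pyridine, rt; then Ac2O, 100 °C
Reagents that add atoms: hydroxylamine hydrochloride, NO.Cl
Why: oximation followed by acetylation and base-induced elimination of acetic acid (aldoxime dehydration) should convert the formyl group into the nitrile without affecting the chromene or the acetal.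

Step 7
Reactants: 12 5-(methoxymethoxy)-2,2-dimethyl-2H-chromene-8-carbonitrile
Product: 14 5-(methoxymethoxy)-2,2-dimethyl-2H-chromene-8-carboximidamide hydrochloride, via lithium bis(silyl)amidinate 13 (not isolated)
Conditions: LiN(SiMe3)2, THF, 0 °C → rt; then HCl in EtOH (2.2 equiv), 0 °C
Reagents that add atoms: lithium bis(trimethylsilyl)amide, [Li+].C[Si](C)(C)[N-][Si](C)(C)C; hydrogen chloride, Cl
Why: addition of the silylamide to the nitrile and brief cold alcoholysis of the N-silyl groups should give the amidinium salt (amidine synthesis from a nitrile), the acid exposure being too short and cold to cleave the aryl MOM ether.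

Step 8
Reactants: 14 5-(methoxymethoxy)-2,2-dimethyl-2H-chromene-8-carboximidamide hydrochloride
Product: 15 3-chloro-3-[5-(methoxymethoxy)-2,2-dimethyl-2H-chromen-8-yl]-3H-diazirine
Conditions: NaOCl (aq), LiCl, DMSO–pentane, 0 °C → rt
Reagents that add atoms: sodium hypochlorite, [Na+].[O-]Cl
Why: Graham oxidation (N-chlorination, base-induced cyclisation and chloride exchange) should give the 3-aryl-3-chlorodiazirine as it does for other donor-substituted benzamidines, and cold basic hypochlorite should neither chlorinate the arene nor epoxidise the chromene.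

Step 9
Reactants: 3 tert-butyl{[4,6-bis(methoxymethoxy)benzofuran-3-yl]oxy}dimethylsilane; 15 3-chloro-3-[5-(methoxymethoxy)-2,2-dimethyl-2H-chromen-8-yl]-3H-diazirine
Product: 18 5,7-bis(methoxymethoxy)-3-[5-(methoxymethoxy)-2,2-dimethyl-2H-chromen-8-yl]-4H-chromen-4-one, via chlorocyclopropane 16 (not isolated), via silyloxybenzopyrylium chloride 17 (not isolated)
Conditions: 3 (1.5 equiv), slow addition of 15, Na2CO3, MeCN, 50 °C, dark
Reagents that add atoms: none
Why: Proposed new method: thermolysis of 15 releases N2 and the aryl(chloro)carbene, which adds across the C2=C3 enol-ether bond of 3 to give the 2-oxabicyclo[3.1.0]hexene 16; because the carbene carbon carries chloride, ionisation is coupled to disrotatory cyclopropyl-to-allyl opening that cleaves the shared C2–C3 bond, so the new carbon ends up between the O–CH carbon and the siloxy carbon, the furan ring becomes the aromatic 4-silyloxybenzopyrylium 17, and chloride desilylates 17 to chromone 18. The closest known reaction types are the Ciamician–Dennstedt carbon-atom insertion of chlorodiazirine-derived aryl(chloro)carbenes into indoles and pyrroles and the dihalocarbene ring expansion of cyclic silyl enol ethers to 2-halo-enones. The three-membered ring is closed by concerted [2+1] carbene addition, and the six-membered ring is not closed by cyclisation at all but arises from the five-membered ring by cleavage of the bond common to both rings of 16. No stereocentre is created, since 18 is achiral and both chloride epimers of 16 converge on it. The step needs chemoselectivity for the furan C2=C3 bond over the chromene C3=C4 bond present in 15 and 18; the former is a doubly oxygen-substituted, phloroglucinol-activated enol ether and is kept in excess while 15 is added slowly, and regiochemistry is fixed because the opening can only place the new carbon between the former C2 and C3.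

Step 10
Reactants: 18 5,7-bis(methoxymethoxy)-3-[5-(methoxymethoxy)-2,2-dimethyl-2H-chromen-8-yl]-4H-chromen-4-one
Product: 20 (3S,4S)-5,7-bis(methoxymethoxy)-3-[5-(methoxymethoxy)-2,2-dimethyl-2H-chromen-8-yl]chroman-4-ol, via racemic isoflavanone 19 (not isolated)
Conditions: RuCl[(S,S)-TsDPEN](p-cymene) (2 mol %), HCO2H/Et3N (5:2), EtOAc, 40 °C
Reagents that add atoms: none
Why: Noyori asymmetric transfer hydrogenation with dynamic kinetic resolution: the ruthenium hydride should first reduce the chromone C2=C3 bond, ketone 19 racemises through its enol under the amine, and the (S,S)-catalyst should reduce the (3S)-enantiomer faster to the (4S)-alcohol cis to the aryl group (same sense as 4-chromanone to (S)-4-chromanol), so C3 is set by catalyst control while the isolated chromene alkene is not reduced.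

Step 11
Reactants: 20 (3S,4S)-5,7-bis(methoxymethoxy)-3-[5-(methoxymethoxy)-2,2-dimethyl-2H-chromen-8-yl]chroman-4-ol
Product: 21 (3S)-5,7-bis(methoxymethoxy)-3-[5-(methoxymethoxy)-2,2-dimethyl-2H-chromen-8-yl]chroman-4-one
Conditions: Dess–Martin periodinane, pyridine, CH2Cl2, 0 °C
Reagents that add atoms: none
Why: Dess–Martin oxidation of the secondary benzylic alcohol under buffered, non-enolising conditions should restore the C4 ketone while C3, which takes no part, keeps its (S) configuration.

Step 12
Reactants: 21 (3S)-5,7-bis(methoxymethoxy)-3-[5-(methoxymethoxy)-2,2-dimethyl-2H-chromen-8-yl]chroman-4-one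
Product: 22 (3S)-5,7-dihydroxy-3-(5-hydroxy-2,2-dimethyl-2H-chromen-8-yl)chroman-4-one
Conditions: HCl (2 M in MeOH), THF, 0 °C → rt
Reagents that add atoms: none
Why: acid-catalysed acetal exchange with methanol should remove the three MOM ethers (the chelated 5-O first) under conditions mild and short enough to avoid acid-catalysed enolisation at C3 and hydration of the chromene, giving the (3S) target.

**Compound list**

1 | 4,6-dihydroxybenzofuran-3(2H)-one | O=C1COc2cc(O)cc(O)c21 | starting material
2 | 4,6-bis(methoxymethoxy)benzofuran-3(2H)-one | O=C1COc2cc(OCOC)cc(OCOC)c21 | intermediate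
3 | tert-butyl{[4,6-bis(methoxymethoxy)benzofuran-3-yl]oxy}dimethylsilane | CC(C)(C)[Si](C)(C)Oc1coc2cc(OCOC)cc(OCOC)c12 | intermediate
4 | 2,4-dihydroxybenzaldehyde | O=Cc1ccc(O)cc1O | starting material
5 | 2-hydroxy-4-(methoxymethoxy)benzaldehyde | O=Cc1ccc(OCOC)cc1O | intermediate
6 | 4-(methoxymethoxy)-2-[(2-methylbut-3-yn-2-yl)oxy]benzaldehyde | O=Cc1ccc(OCOC)cc1OC(C)(C)C#C | intermediate
7 | 2-hydroxy-4-(methoxymethoxy)-3-(3-methylbuta-1,2-dien-1-yl)benzaldehyde (allenylphenol) | O=Cc1ccc(OCOC)c(C=C=C(C)C)c1O | intermediate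
8 | 4-(methoxymethoxy)-5-(3-methylbut-2-en-1-ylidene)-6-oxocyclohexa-1,3-diene-1-carbaldehyde (ortho-quinone methide) | O=C1C(C=O)=CC=C(OCOC)C1=CC=C(C)C | intermediate
9 | 5-(methoxymethoxy)-2,2-dimethyl-2H-chromene-8-carbaldehyde | CC1(C)C=Cc2c(OCOC)ccc(C=O)c2O1 | intermediate
10 | 5-(methoxymethoxy)-2,2-dimethyl-2H-chromene-8-carbaldehyde oxime | ON=Cc1ccc(OCOC)c2C=CC(C)(C)Oc12 | intermediate
11 | 5-(methoxymethoxy)-2,2-dimethyl-2H-chromene-8-carbaldehyde O-acetyloxime | CC(=O)ON=Cc1ccc(OCOC)c2C=CC(C)(C)Oc12 | intermediate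
12 | 5-(methoxymethoxy)-2,2-dimethyl-2H-chromene-8-carbonitrile | N#Cc1ccc(OCOC)c2C=CC(C)(C)Oc12 | intermediate
13 | lithium N,N'-bis(trimethylsilyl)-5-(methoxymethoxy)-2,2-dimethyl-2H-chromene-8-carboximidamidate | [Li+].C[Si](C)(C)[N-]C(=N[Si](C)(C)C)c1ccc(OCOC)c2C=CC(C)(C)Oc12 | intermediate
14 | 5-(methoxymethoxy)-2,2-dimethyl-2H-chromene-8-carboximidamide hydrochloride | NC(=[NH2+])c1ccc(OCOC)c2C=CC(C)(C)Oc12.[Cl-] | intermediate
15 | 3-chloro-3-[5-(methoxymethoxy)-2,2-dimethyl-2H-chromen-8-yl]-3H-diazirine | ClC1(N=N1)c1ccc(OCOC)c2C=CC(C)(C)Oc12 | intermediate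
16 | 6b-[(tert-butyldimethylsilyl)oxy]-1-chloro-4,6-bis(methoxymethoxy)-1-[5-(methoxymethoxy)-2,2-dimethyl-2H-chromen-8-yl]-1a,6b-dihydro-1H-cyclopropa[b]benzofuran (racemic, cis-fused, both chloride epimers) | CC(C)(C)[Si](C)(C)OC12c3c(OCOC)cc(OCOC)cc3OC1C2(Cl)c1ccc(OCOC)c2C=CC(C)(C)Oc12 | intermediate
17 | 4-[(tert-butyldimethylsilyl)oxy]-5,7-bis(methoxymethoxy)-3-[5-(methoxymethoxy)-2,2-dimethyl-2H-chromen-8-yl]chromenylium chloride | [Cl-].CC(C)(C)[Si](C)(C)Oc1c(-c2ccc(OCOC)c3C=CC(C)(C)Oc23)c[o+]c2cc(OCOC)cc(OCOC)c12 | intermediate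
18 | 5,7-bis(methoxymethoxy)-3-[5-(methoxymethoxy)-2,2-dimethyl-2H-chromen-8-yl]-4H-chromen-4-one | CC1(C)C=Cc2c(OCOC)ccc(C3=COc4cc(OCOC)cc(OCOC)c4C3=O)c2O1 | intermediate
19 | racemic 5,7-bis(methoxymethoxy)-3-[5-(methoxymethoxy)-2,2-dimethyl-2H-chromen-8-yl]chroman-4-one | CC1(C)C=Cc2c(OCOC)ccc(C3COc4cc(OCOC)cc(OCOC)c4C3=O)c2O1 | intermediate
20 | (3S,4S)-5,7-bis(methoxymethoxy)-3-[5-(methoxymethoxy)-2,2-dimethyl-2H-chromen-8-yl]chroman-4-ol (cis) | CC1(C)C=Cc2c(OCOC)ccc([C@H]3COc4cc(OCOC)cc(OCOC)c4[C@H]3O)c2O1 | intermediate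
21 | (3S)-5,7-bis(methoxymethoxy)-3-[5-(methoxymethoxy)-2,2-dimethyl-2H-chromen-8-yl]chroman-4-one | CC1(C)C=Cc2c(OCOC)ccc([C@H]3COc4cc(OCOC)cc(OCOC)c4C3=O)c2O1 | intermediate
22 | (3S)-5,7-dihydroxy-3-(5-hydroxy-2,2-dimethyl-2H-chromen-8-yl)chroman-4-one | CC1(C)C=Cc2c(O)ccc([C@H]3COc4cc(O)cc(O)c4C3=O)c2O1 | target

**Step count and risks**

Total steps: 12. Longest linear sequence: 10 steps (4 → 22, steps 3 to 12).

Steps most likely to fail:

1. Step 9 (Proposed new method). The donor-substituted aryl(chloro)carbene may be consumed by chromene double bonds, or the diazirine may ionise or decompose before the carbene adds to the enol ether. Fallback, from 3 and 9, returning at 18; it also removes the need for 12 to 15. Silyl enol ether 3 is treated with dibromocarbene (CHBr3, KOt-Bu, pentane, −20 °C → rt). The gem-dibromocyclopropane F1 should open in the flask, with loss of the silyl bromide, to 3-bromo-5,7-bis(methoxymethoxy)-4H-chromen-4-one F2, so the ring is still made by one-carbon expansion of the furan ring. Aldehyde 9 is taken by Dakin-type oxidation (H2O2, cat. (PhSe)2, CH2Cl2) to the aryl formate F3 and by methanolysis (K2CO3, MeOH) to the phenol F4. F4 is converted into the triflate F5 (Tf2O, pyridine) and then the pinacol boronic ester F6 (B2pin2, Pd(dppf)Cl2, KOAc, dioxane, 80 °C). Suzuki–Miyaura coupling of F2 with F6 (Pd(PPh3)4, K2CO3, dioxane/H2O, 80 °C) should give 18.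

2. Step 10. Reduction of the hindered, electron-rich C4 carbonyl (flanked by the 5-O substituent) may be slow, so the reaction could stall at the racemic ketone or give poor cis selectivity; the electron-rich benzylic alcohol may also ionise under the formic acid medium. Fallback, from 18, returning at 21. Conjugate reduction of 18 with LiBH(s-Bu)3 (THF, −78 °C) and O-acylation of the enolate with allyl chloroformate give the allyl enol carbonate F7. Pd-catalysed decarboxylative asymmetric protonation (Pd2(dba)3, the t-Bu-PHOX enantiomer that leads to the (3S) product, Meldrum's acid as proton source, dioxane, 40 °C) should then give 21 directly, without passing through the alcohol.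

3. Step 12. Acid-catalysed enolisation may erode the C3 configuration, and acid may hydrate the chromene. Fallback, from 18, returning at 22: the protecting groups are exchanged before the stereocentre exists. Acid methanolysis of achiral 18 (HCl, MeOH, 50 °C) gives the triol isoflavone F8, which is silylated (TBSOTf, 2,6-lutidine, CH2Cl2) to the tris-silyl ether F9. The transfer hydrogenation of step 10 (through the racemic ketone F10) gives the cis-alcohol F11, and Dess–Martin oxidation gives the (3S)-ketone F12. Near-neutral desilylation (Et3N·3HF, THF, 0 °C) then gives 22.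

**Further compounds**

F1 | step 9 | 6b-[(tert-butyldimethylsilyl)oxy]-1,1-dibromo-4,6-bis(methoxymethoxy)-1a,6b-dihydro-1H-cyclopropa[b]benzofuran | CC(C)(C)[Si](C)(C)OC12c3c(OCOC)cc(OCOC)cc3OC1C2(Br)Br
F2 | step 9 | 3-bromo-5,7-bis(methoxymethoxy)-4H-chromen-4-one | O=c1c(Br)coc2cc(OCOC)cc(OCOC)c12
F3 | step 9 | 5-(methoxymethoxy)-2,2-dimethyl-2H-chromen-8-yl formate | O=COc1ccc(OCOC)c2C=CC(C)(C)Oc12
F4 | step 9 | 5-(methoxymethoxy)-2,2-dimethyl-2H-chromen-8-ol | Oc1ccc(OCOC)c2C=CC(C)(C)Oc12
F5 | step 9 | 5-(methoxymethoxy)-2,2-dimethyl-2H-chromen-8-yl trifluoromethanesulfonate | FC(F)(F)S(=O)(=O)Oc1ccc(OCOC)c2C=CC(C)(C)Oc12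
F6 | step 9 | 2-[5-(methoxymethoxy)-2,2-dimethyl-2H-chromen-8-yl]-4,4,5,5-tetramethyl-1,3,2-dioxaborolane | CC1(C)OB(OC1(C)C)c1ccc(OCOC)c2C=CC(C)(C)Oc12
F7 | step 10 | allyl 5,7-bis(methoxymethoxy)-3-[5-(methoxymethoxy)-2,2-dimethyl-2H-chromen-8-yl]-2H-chromen-4-yl carbonate | C=CCOC(=O)OC1=C(c2ccc(OCOC)c3C=CC(C)(C)Oc23)COc2cc(OCOC)cc(OCOC)c12
F8 | step 12 | 5,7-dihydroxy-3-(5-hydroxy-2,2-dimethyl-2H-chromen-8-yl)-4H-chromen-4-one | CC1(C)C=Cc2c(O)ccc(C3=COc4cc(O)cc(O)c4C3=O)c2O1
F9 | step 12 | 5,7-bis[(tert-butyldimethylsilyl)oxy]-3-{5-[(tert-butyldimethylsilyl)oxy]-2,2-dimethyl-2H-chromen-8-yl}-4H-chromen-4-one | CC1(C)C=Cc2c(O[Si](C)(C)C(C)(C)C)ccc(C3=COc4cc(O[Si](C)(C)C(C)(C)C)cc(O[Si](C)(C)C(C)(C)C)c4C3=O)c2O1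
F10 | step 12 | racemic 5,7-bis[(tert-butyldimethylsilyl)oxy]-3-{5-[(tert-butyldimethylsilyl)oxy]-2,2-dimethyl-2H-chromen-8-yl}chroman-4-one | CC1(C)C=Cc2c(O[Si](C)(C)C(C)(C)C)ccc(C3COc4cc(O[Si](C)(C)C(C)(C)C)cc(O[Si](C)(C)C(C)(C)C)c4C3=O)c2O1
F11 | step 12 | (3S,4S)-5,7-bis[(tert-butyldimethylsilyl)oxy]-3-{5-[(tert-butyldimethylsilyl)oxy]-2,2-dimethyl-2H-chromen-8-yl}chroman-4-ol | CC1(C)C=Cc2c(O[Si](C)(C)C(C)(C)C)ccc([C@H]3COc4cc(O[Si](C)(C)C(C)(C)C)cc(O[Si](C)(C)C(C)(C)C)c4[C@H]3O)c2O1
F12 | step 12 | (3S)-5,7-bis[(tert-butyldimethylsilyl)oxy]-3-{5-[(tert-butyldimethylsilyl)oxy]-2,2-dimethyl-2H-chromen-8-yl}chroman-4-one | CC1(C)C=Cc2c(O[Si](C)(C)C(C)(C)C)ccc([C@H]3COc4cc(O[Si](C)(C)C(C)(C)C)cc(O[Si](C)(C)C(C)(C)C)c4C3=O)c2O1
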